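**Strategy.** Ring B is read as a Diels–Alder adduct (drimane numbering): the C7=C8 alkene with its C8 methyl is the 1,4-dihydro form of a 6,8(12)-diene, which a vinylallene (C5–C8, C12) and an (E)-enal (C9=C10, C11) give on cycloaddition. One Lewis-acid-promoted intramolecular Diels–Alder reaction of an acyclic keto-trienal, built from geranyl acetate, forges the ring-fusion bond C5–C10 together with C8–C9, closes rings A and B at once and sets C5, C9 and C10. The feature exploited is the four-carbon tether C1–C4 (gem-dimethyl at C4), whose equatorial C2 oxygen dictates the face. Dissolving-metal 1,4-reduction then delivers the C7=C8 alkene.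

Key step: step 7

Remark on locants: bicyclic compounds use drimane numbering (ring A = C1–C5, C10; ring B = C5–C10; C11 on C9; C12 on C8; gem-dimethyl on C4; angular methyl on C10). TMPO = (2,2,6,6-tetramethylpiperidin-1-yl)oxy.

Assumption: in step 2 the enantiomer of the commercial imidazolidinone that delivers the (S)-configured α-oxyaminated aldehyde is used; both enantiomers are sold.

Step 1
Reactants: 1 geranyl acetate
Product: 3 (2E)-3-methyl-6-oxohex-2-en-1-yl acetate, via secondary ozonide 2 (not isolated)
Conditions: O3 (1.0 equiv, indicator end-point), CH2Cl2, pyridine, −78 °C; then Me2S, −78 °C → rt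
Reagents that add atoms: ozone, [O-][O+]=O
Why: Chemoselective ozonolysis: ozone should attack the electron-rich terminal trisubstituted alkene much faster than the alkene deactivated by the allylic acetate, and reductive work-up of the ozonide should give the aldehyde with the (E)-alkene untouched.

Step 2
Reactants: 3 (2E)-3-methyl-6-oxohex-2-en-1-yl acetate
Product: 4 (2E,5S)-3-methyl-6-oxo-5-TMPO-hex-2-en-1-yl acetate
Conditions: TEMPO (1.2 equiv), CuCl2·2H2O (10 mol %), second-generation MacMillan imidazolidinone·TFA (20 mol %), air, acetone, −10 °C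
Reagents that add atoms: TEMPO, CC1(C)CCCC(C)(C)N1[O]
Why: Organocatalytic enamine α-oxyamination: the imidazolidinone forms the (E)-enamine and its shielded face should direct C–O bond formation with copper-activated TEMPO, setting the (S) centre that becomes C2; such α-aminoxy aldehydes are configurationally stable.

Step 3
Reactants: 4 (2E,5S)-3-methyl-6-oxo-5-TMPO-hex-2-en-1-yl acetate; 5 3-chloro-3-methylbut-1-yne
Product: 6 (2E,5S)-6-hydroxy-3,7,7-trimethyl-5-TMPO-non-2-en-8-yn-1-yl acetate (both C6 epimers)
Conditions: Zn dust (activated), THF, 0 °C → rt; aq. NH4Cl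
Reagents that add atoms: none
Why: Barbier-type propargylation: zinc should insert into the tertiary propargylic chloride to give an allenylzinc species that adds through its dimethyl-substituted carbon (SE2′), creating the quaternary C4 next to a terminal alkyne; the carbinol centre forms as an epimer mixture that step 6 erases.

Step 4
Reactants: 6 (2E,5S)-6-hydroxy-3,7,7-trimethyl-5-TMPO-non-2-en-8-yn-1-yl acetate; 7 propargyl bromide
Product: 10 (2E,5S,8E)-6-hydroxy-3,7,7-trimethyl-5-TMPO-dodeca-2,8,10,11-tetraen-1-yl acetate, via alkenylzirconocene chloride 8 (not isolated), via alkenylzinc chloride 9 (not isolated)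
Conditions: Cp2Zr(H)Cl (2.2 equiv), THF, 0 °C → rt; ZnCl2 (1.2 equiv), 0 °C; Pd(PPh3)4 (5 mol %), 0 °C → rt
Reagents that add atoms: none
Why: Hydrozirconation adds Zr–H syn with the metal on the terminal carbon to give the (E)-alkenyl metal, and transmetalation to zinc followed by a Negishi-type coupling, in which zerovalent palladium opens propargyl bromide in an SN2′ sense to an allenylpalladium species, should deliver the terminal vinylallene; one equivalent of Cp2Zr(H)Cl is consumed by the free hydroxyl, which returns on work-up.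

Step 5
Reactants: 10 (2E,5S,8E)-6-hydroxy-3,7,7-trimethyl-5-TMPO-dodeca-2,8,10,11-tetraen-1-yl acetate
Product: 11 (2E,5S,8E)-3,7,7-trimethyl-5-TMPO-dodeca-2,8,10,11-tetraene-1,6-diol
Conditions: K2CO3 (0.2 equiv), MeOH, 0 °C → rt
Reagents that add atoms: none
Why: Base-catalysed transesterification (methanolysis) should free the allylic alcohol without touching the alkoxyamine or the allene, and it is run before the ketone exists so that C2 cannot epimerise.

Step 6
Reactants: 11 (2E,5S,8E)-3,7,7-trimethyl-5-TMPO-dodeca-2,8,10,11-tetraene-1,6-diol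
Product: 12 (2E,5S,8E)-3,7,7-trimethyl-6-oxo-5-TMPO-dodeca-2,8,10,11-tetraenal
Conditions: Dess–Martin periodinane (3 equiv), NaHCO3, CH2Cl2, 0 °C → rt
Reagents that add atoms: none
Why: Dess–Martin oxidation should convert the allylic alcohol into the (E)-enal and the hindered secondary alcohol into the ketone in one operation under neutral conditions, so that the α-oxygenated centre C2 and the enal geometry are kept.

Step 7
Reactants: 12 (2E,5S,8E)-3,7,7-trimethyl-6-oxo-5-TMPO-dodeca-2,8,10,11-tetraenal
Product: 13 (2S,5S,9R,10R)-3-oxo-2-TMPO-drima-6,8(12)-dien-11-al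
Conditions: Me2AlCl (2.2 equiv), CH2Cl2, −78 → −20 °C; aq. Rochelle salt
Reagents that add atoms: none
Why: Me2AlCl binds the enal oxygen and lowers its LUMO, so that the s-cis vinylallene (C5=C6–C7=C8) should add suprafacially across C9=C10 in a concerted, asynchronous [4+2] cycloaddition in which the bond from C5 to the β-carbon C10 is the more advanced one; the closest known reaction types are the Lewis-acid-promoted intramolecular Diels–Alder reaction of (2E)-deca-2,8,10-trienals and the intramolecular Diels–Alder reaction of vinylallenes. Ring B closes as the cycloadduct ring (bonds C5–C10 and C8–C9), and ring A closes in the same event through the four-carbon tether C1–C4 in the fused (type 1) mode with a chair-like tether. C9 and C10 follow from the (E)-geometry of the dienophile (formyl cis to the angular methyl), the trans ring fusion at C5/C10 from the endo transition state with the complexed formyl group under the diene, and the absolute sense of all three from C2, whose bulky aminoxy group must sit equatorial on the chair tether because an axial position would be syn-pentane to the axial methyls on C4 and C10. The step needs endo over exo selectivity (trans over cis fusion) and reaction at the internal allene π bond only; the first is secured by Lewis-acid activation at low temperature, the second by the tether length, which lets only C8 reach C9. The adduct carries the exocyclic C8=C12 methylene and the C6=C7 alkene that step 9 converts into the C7=C8 alkene.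

Step 8
Reactants: 13 (2S,5S,9R,10R)-3-oxo-2-TMPO-drima-6,8(12)-dien-11-al
Product: 14 (2S,3S,5S,9R,10R)-2-TMPO-drima-6,8(12)-diene-3,11-diol
Conditions: NaBH4, MeOH/THF, −40 → 0 °C (crude 13 used directly)
Reagents that add atoms: none
Why: Borohydride reduction: the aldehyde gives the C11 alcohol, and hydride should attack the C3 ketone along the axial trajectory from the face opposite the axial methyls on C4 and C10, setting the equatorial (3S) alcohol trans to the C2 oxygen as is usual for 4,4-dimethyl-3-keto decalins.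

Step 9
Reactants: 14 (2S,3S,5S,9R,10R)-2-TMPO-drima-6,8(12)-diene-3,11-diol
Product: 15 (2S,3S,5S,9R,10R)-drim-7-ene-2,3,11-triol
Conditions: Li (10 equiv), NH3(l)/THF, t-BuOH, −78 °C; then NH4Cl
Reagents that add atoms: none
Why: Birch-type dissolving-metal reduction: the conjugated diene takes up two electrons, the first proton should go to C12 and the resulting allyl anion should be protonated at its less substituted end C6, so that 1,4-reduction gives the trisubstituted C7=C8 alkene and the C8 methyl; the same conditions cleave the weak N–O bond to free the C2 hydroxyl and leave the isolated alkene alone.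

Step 10
Reactants: 15 (2S,3S,5S,9R,10R)-drim-7-ene-2,3,11-triol; 16 umbelliferone
Product: 17 7-{[(2S,3S,5S,9R,10R)-2,3-dihydroxydrim-7-en-11-yl]oxy}-2H-chromen-2-one (CNP0124364.1)
Conditions: PPh3 (2.5 equiv), DIAD (2.5 equiv), THF, 0 → 40 °C
Reagents that add atoms: none
Why: Mitsunobu etherification: the acidic phenol (pKa about 8) should be alkylated by the activated primary C11 alcohol, while the two secondary alcohols of the rigid trans-diequatorial diol are hindered and cannot close to an epoxide; no stereocentre is involved.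

**Compound list**

1 | geranyl acetate, (2E)-3,7-dimethylocta-2,6-dien-1-yl acetate | CC(=O)OC/C=C(\C)CCC=C(C)C | starting material
2 | secondary ozonide of the 6,7-alkene, (2E)-5-(5,5-dimethyl-1,2,4-trioxolan-3-yl)-3-methylpent-2-en-1-yl acetate | CC(=O)OC/C=C(\C)CCC1OOC(C)(C)O1 | intermediate (not isolated)
3 | (2E)-3-methyl-6-oxohex-2-en-1-yl acetate | CC(=O)OC/C=C(\C)CCC=O | intermediate
4 | (2E,5S)-3-methyl-6-oxo-5-TMPO-hex-2-en-1-yl acetate | CC(=O)OC/C=C(\C)C[C@H](ON1C(C)(C)CCCC1(C)C)C=O | intermediate
5 | 3-chloro-3-methylbut-1-yne | CC(C)(Cl)C#C | starting material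
6 | (2E,5S)-6-hydroxy-3,7,7-trimethyl-5-TMPO-non-2-en-8-yn-1-yl acetate (C6 epimers) | CC(=O)OC/C=C(\C)C[C@H](ON1C(C)(C)CCCC1(C)C)C(O)C(C)(C)C#C | intermediate
7 | propargyl bromide, 3-bromoprop-1-yne | C#CCBr | starting material
8 | (E)-alkenylzirconocene chloride from 6 (cyclopentadienyl rings drawn σ-bonded; hydroxyl drawn free) | CC(=O)OC/C=C(\C)C[C@H](ON1C(C)(C)CCCC1(C)C)C(O)C(C)(C)/C=C/[Zr](Cl)(C1C=CC=C1)C1C=CC=C1 | intermediate (not isolated)
9 | (E)-alkenylzinc chloride from 8 | CC(=O)OC/C=C(\C)C[C@H](ON1C(C)(C)CCCC1(C)C)C(O)C(C)(C)/C=C/[Zn]Cl | intermediate (not isolated)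
10 | (2E,5S,8E)-6-hydroxy-3,7,7-trimethyl-5-TMPO-dodeca-2,8,10,11-tetraen-1-yl acetate (C6 epimers) | CC(=O)OC/C=C(\C)C[C@H](ON1C(C)(C)CCCC1(C)C)C(O)C(C)(C)/C=C/C=C=C | intermediate
11 | (2E,5S,8E)-3,7,7-trimethyl-5-TMPO-dodeca-2,8,10,11-tetraene-1,6-diol (C6 epimers) | OC/C=C(\C)C[C@H](ON1C(C)(C)CCCC1(C)C)C(O)C(C)(C)/C=C/C=C=C | intermediate
12 | (2E,5S,8E)-3,7,7-trimethyl-6-oxo-5-TMPO-dodeca-2,8,10,11-tetraenal | O=C/C=C(\C)C[C@H](ON1C(C)(C)CCCC1(C)C)C(=O)C(C)(C)/C=C/C=C=C | intermediate
13 | (2S,5S,9R,10R)-3-oxo-2-TMPO-drima-6,8(12)-dien-11-al; trans-fused, equatorial C2 TMPO, equatorial C9 formyl cis to the C10 methyl | C=C1C=C[C@@H]2C(C)(C)C(=O)[C@@H](ON3C(C)(C)CCCC3(C)C)C[C@@]2(C)[C@@H]1C=O | intermediate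
14 | (2S,3S,5S,9R,10R)-2-TMPO-drima-6,8(12)-diene-3,11-diol | C=C1C=C[C@@H]2C(C)(C)[C@H](O)[C@@H](ON3C(C)(C)CCCC3(C)C)C[C@@]2(C)[C@@H]1CO | intermediate
15 | (2S,3S,5S,9R,10R)-drim-7-ene-2,3,11-triol | CC1=CC[C@@H]2C(C)(C)[C@H](O)[C@@H](O)C[C@@]2(C)[C@@H]1CO | intermediate
16 | umbelliferone, 7-hydroxy-2H-chromen-2-one | Oc1ccc2ccc(=O)oc2c1 | starting material
17 | 7-{[(2S,3S,5S,9R,10R)-2,3-dihydroxydrim-7-en-11-yl]oxy}-2H-chromen-2-one | CC1=CC[C@@H]2C(C)(C)[C@H](O)[C@@H](O)C[C@@]2(C)[C@@H]1COc1ccc2ccc(=O)oc2c1 | target

**Step count and risks**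

Total step count: 10. Longest linear sequence: 10 steps (from geranyl acetate 1).

Most likely to fail, in this order: step 7, step 9, step 10.

Step 7. The exo transition state may compete and give cis ring fusion, because the trans-fused transition state has to build the 1,3-diaxial contact between the C4 and C10 methyls. The Lewis acid may also degrade or oligomerise the vinylallene before cycloaddition. The fallback sets out from 12 and comes back at 13 and replaces Lewis-acid activation by an ionic Diels–Alder reaction. Aldehyde-selective acetalisation of 12 (1,2-bis(trimethylsilyloxy)ethane, cat. TMSOTf, CH2Cl2, −78 °C) would give the ethylene acetal of 12, F1. Catalytic TfOH at −78 → −40 °C would open F1 to an alkoxy-substituted allyl cation, a far more reactive dienophile that cyclises at lower temperature, giving the ethylene acetal of 13, F2. Mild hydrolysis (PPTS, wet acetone) returns 13.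

Step 9. The allyl anion may be protonated partly at the substituted end C8, which gives 1,2-reduction to the 6-ene with an uncontrolled C8 centre, and over-reduction or base-induced alkene migration may add to the loss. The fallback sets out from 13 and comes back at 15. It moves the diene into ring B, where it is s-cis and can be hydrogenated 1,4 by a chromium catalyst:
- DBU (cat.) conjugates the β,γ-unsaturated aldehyde to (2S,5S,10R)-3-oxo-2-TMPO-drima-6,8-dien-11-al, F3.
- Luche reduction (NaBH4, CeCl3·7H2O, MeOH, −20 °C) gives (2S,3S,5S,10R)-2-TMPO-drima-6,8-diene-3,11-diol, F4.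
- (η6-naphthalene)Cr(CO)3 (cat.), H2 (50 bar), THF, 45 °C adds hydrogen 1,4 to C6 and C9 from the face opposite the C10 methyl, giving (2S,3S,5S,9R,10R)-2-TMPO-drim-7-ene-3,11-diol, F5.
- Zn, AcOH/THF/H2O, 50 °C cleaves the N–O bond to give 15.

Step 10. Activation of the β-branched primary C11 alcohol may be slow, and the free 2,3-diol may tie up the phosphonium reagent as a cyclic phosphorane, so that conversion stalls. The fallback sets out from 15 and comes back at 17 and replaces the redox condensation by protection and SN2 displacement: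
- 2,2-dimethoxypropane, CSA gives the 2,3-acetonide of 15, F6.
- Tf2O, 2,6-lutidine, CH2Cl2, −78 °C gives the C11 triflate, F7.
- Umbelliferone 16, Cs2CO3, DMF, 0 °C → rt gives the acetonide of 17, F8.
- AcOH/H2O, 40 °C releases 17.

Further compounds
F1 | step 7 | ethylene acetal of 12, 2-[(1E,4S,7E)-2,6,6-trimethyl-5-oxo-4-TMPO-undeca-1,7,9,10-tetraen-1-yl]-1,3-dioxolane | C1(OCCO1)/C=C(\C)C[C@H](ON2C(C)(C)CCCC2(C)C)C(=O)C(C)(C)/C=C/C=C=C
F2 | step 7 | ethylene acetal of 13, (2S,5S,9R,10R)-11,11-(ethylenedioxy)-2-TMPO-drima-6,8(12)-dien-3-one | C=C1C=C[C@@H]2C(C)(C)C(=O)[C@@H](ON3C(C)(C)CCCC3(C)C)C[C@@]2(C)[C@@H]1C1OCCO1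
F3 | step 9 | (2S,5S,10R)-3-oxo-2-TMPO-drima-6,8-dien-11-al | CC1=C(C=O)[C@]2(C)C[C@H](ON3C(C)(C)CCCC3(C)C)C(=O)C(C)(C)[C@H]2C=C1
F4 | step 9 | (2S,3S,5S,10R)-2-TMPO-drima-6,8-diene-3,11-diol | CC1=C(CO)[C@]2(C)C[C@H](ON3C(C)(C)CCCC3(C)C)[C@@H](O)C(C)(C)[C@H]2C=C1
F5 | step 9 | (2S,3S,5S,9R,10R)-2-TMPO-drim-7-ene-3,11-diol | CC1=CC[C@@H]2C(C)(C)[C@H](O)[C@@H](ON3C(C)(C)CCCC3(C)C)C[C@@]2(C)[C@@H]1CO
F6 | step 10 | (2S,3S,5S,9R,10R)-2,3-O-isopropylidene-drim-7-ene-2,3,11-triol | CC1=CC[C@@H]2C(C)(C)[C@H](OC(C)(C)O3)[C@@H]3C[C@@]2(C)[C@@H]1CO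
F7 | step 10 | C11 trifluoromethanesulfonate of F6 | CC1=CC[C@@H]2C(C)(C)[C@H](OC(C)(C)O3)[C@@H]3C[C@@]2(C)[C@@H]1COS(=O)(=O)C(F)(F)F
F8 | step 10 | 2,3-O-isopropylidene derivative of 17 | CC1=CC[C@@H]2C(C)(C)[C@H](OC(C)(C)O3)[C@@H]3C[C@@]2(C)[C@@H]1COc1ccc2ccc(=O)oc2c1
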